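## Retrosynthetic overview

1. Feature: the indoline C2–C3 bond joins quaternary C3 (aryl, CO2Me, CH2CH2N) to C2, a carbon of ring A (cyclohexane) whose ring neighbour leads through CH2–CH2 to the spiro carbon bearing the amine nitrogen. With that CH2–CH2 unit as an alkene this is an α-aryl γ,δ-unsaturated acid, the retron of an Ireland–Claisen rearrangement of an aryl-acetate ester of a cyclohexenol whose carbinol carbon is next to the spiro carbon.
2. Key disconnection: C2–C3 by a [3,3] ring switch from the eight-membered lactone 22 (N–CH2CH2–CH(Ar)–CO–O spanning spiro carbon and allylic carbinol) to the azocane diacid 26. The ring-A carboxyl is carried as the free acid (a carboxylate under the base) so that its allylic α-hydrogen is not removed, and the aryl halide is an iodide so that the later azidation is feasible.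
3. After: alkene reduction, then N1–C2 by rhodium-nitrene insertion of the aryl azide into the C2–H bond, N-carbamate, desilylation.
4. Before: the lactone ester bond comes from an Evans–Tishchenko reduction that also sets the pyrrolidine carbinol; the N–CH2 bond comes from reductive amination; the spiro-cyclohexenol comes from an exo Diels–Alder reaction of a 2-methylidene-pyrrolidin-3-one with a 5-silyloxy-penta-2,4-dienoate, resolved once.
5. Ring order: pyrrolidine (bought) → cyclohexene ring A (step 5) → eight-membered lactone (step 12) → azocane by ring switch (step 13) → indoline (step 17).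

Key step: step 13

Remarks on the chemistry:
- Compounds 6, 8, 14 and 15 are taken as commercial.
- The material is racemic through 11 and is resolved in step 6; the absolute configuration is to be confirmed by anomalous X-ray dispersion on a crystalline iodoarene such as 19 or 27.
- The carbon α to the aryl-acetate carbonyl is carried as both epimers from 16 to 22 and becomes planar in step 13.
- Labels: 1-azaspiro[4.5]decane numbering is used for 11–24 (N1, C4 carbinol/ketone carbon, C5 spiro carbon, C6 oxygen-bearing allylic carbon, C7=C8, C9 carboxyl-bearing carbon, C10). Indoline C2 of the target is the former C8.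

## Route

Step 1
Reactants: 1 1-tert-butyl 2-methyl 3-oxopyrrolidine-1,2-dicarboxylate
Product: 4 tert-butyl 2-[(dimethylamino)methyl]-3-oxopyrrolidine-1-carboxylate (racemic), via lithium 1-(tert-butoxycarbonyl)-3-oxopyrrolidine-2-carboxylate 2 (not isolated), via 1-(tert-butoxycarbonyl)-2-[(dimethylamino)methyl]-3-oxopyrrolidine-2-carboxylic acid 3 (not isolated)
Conditions: LiOH, THF/H2O, 0 °C → rt; then Me2NH·HCl, 37% aq. CH2O, AcOH (pH 5), rt
Reagents that add atoms: formaldehyde, C=O; dimethylamine hydrochloride, CNC.Cl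
Why: Saponification gives the β-keto carboxylate, whose Mannich reaction takes place at the doubly activated C2 and is followed by loss of CO2 (Mannich reaction of a β-keto acid), so the aminomethyl group should end at C2 and not at C4.

Step 2
Reactants: 4 tert-butyl 2-[(dimethylamino)methyl]-3-oxopyrrolidine-1-carboxylate
Product: 5 {[1-(tert-butoxycarbonyl)-3-oxopyrrolidin-2-yl]methyl}trimethylammonium iodide
Conditions: MeI, acetone, 0 °C → rt
Reagents that add atoms: iodomethane, CI
Why: Menshutkin N-methylation turns the Mannich base into a storable salt that should release the enone only when base is added.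

Step 3
Reactants: 6 malondialdehyde tetrabutylammonium salt
Product: 7 (E)-3-[(tert-butyldimethylsilyl)oxy]prop-2-enal
Conditions: t-BuMe2SiCl, CH2Cl2, 0 °C → rt
Reagents that add atoms: tert-butyldimethylsilyl chloride, CC(C)(C)[Si](C)(C)Cl
Why: The ambident malondialdehyde enolate is silylated at oxygen, giving the E vinylogous silyl ester.

Step 4
Reactants: 7 (E)-3-[(tert-butyldimethylsilyl)oxy]prop-2-enal; 8 tert-butyl (triphenyl-λ5-phosphanylidene)acetate
Product: 9 tert-butyl (2E,4E)-5-[(tert-butyldimethylsilyl)oxy]penta-2,4-dienoate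
Conditions: toluene, 70 °C
Reagents that add atoms: none
Why: Wittig olefination with a stabilised ylide should form the new C2=C3 bond E and leave the E enol ether untouched, giving the E,E diene.

Step 5
Reactants: 5 {[1-(tert-butoxycarbonyl)-3-oxopyrrolidin-2-yl]methyl}trimethylammonium iodide; 9 tert-butyl (2E,4E)-5-[(tert-butyldimethylsilyl)oxy]penta-2,4-dienoate
Product: 11 rac-di-tert-butyl (5S,6R,9R)-6-[(tert-butyldimethylsilyl)oxy]-4-oxo-1-azaspiro[4.5]dec-7-ene-1,9-dicarboxylate (6-O and N1 and 9-CO2 on one ring face), via tert-butyl 2-methylidene-3-oxopyrrolidine-1-carboxylate 10 (not isolated)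
Conditions: K2CO3, 2,6-di-tert-butyl-4-methylphenol (cat.), 9 (1.5 equiv), MeCN, 50 °C
Reagents that add atoms: none
Why: E1cB loss of NMe3 releases the s-cis-locked enone in the presence of the diene, and a normal-demand Diels–Alder reaction should join the ester-bearing diene terminus to the exocyclic CH2 and the silyloxy-bearing terminus to the N-substituted carbon (ortho rule of a 1-oxy diene); the E,E diene makes 6-O and 9-CO2 cis, and addition exo to the ring ketone, as is usual for ring-locked α-methylene carbonyl dienophiles, places both cis to nitrogen.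

Step 6
Reactants: 11 rac-di-tert-butyl (5S,6R,9R)-6-[(tert-butyldimethylsilyl)oxy]-4-oxo-1-azaspiro[4.5]dec-7-ene-1,9-dicarboxylate
Product: 12 di-tert-butyl (5S,6R,9R)-6-[(tert-butyldimethylsilyl)oxy]-4-oxo-1-azaspiro[4.5]dec-7-ene-1,9-dicarboxylate (single enantiomer)
Conditions: preparative supercritical-fluid chromatography, amylose tris(3,5-dimethylphenylcarbamate) phase, CO2/i-PrOH
Reagents that add atoms: none
Why: Resolution of the racemate on a chiral stationary phase supplies the enantiomer whose three centres map onto the target.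

Step 7
Reactants: 12 di-tert-butyl (5S,6R,9R)-6-[(tert-butyldimethylsilyl)oxy]-4-oxo-1-azaspiro[4.5]dec-7-ene-1,9-dicarboxylate
Product: 13 di-tert-butyl (5S,6R,9R)-6-hydroxy-4-oxo-1-azaspiro[4.5]dec-7-ene-1,9-dicarboxylate
Conditions: HF·pyridine, pyridine/THF, 0 °C → rt
Reagents that add atoms: none
Why: Fluoride cleaves the allylic silyl ether under weakly acidic conditions that should keep the carbamate and the tert-butyl ester and avoid retro-aldol opening of the β-hydroxy ketone.

Step 8
Reactants: 14 methyl 2-(2-iodophenyl)acetate; 15 2-bromo-1,1-dimethoxyethane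
Product: 16 methyl 2-(2-iodophenyl)-4,4-dimethoxybutanoate (racemic)
Conditions: NaN(SiMe3)2, THF/DMPU, −78 °C; then 15, NaI (cat.), → 50 °C
Reagents that add atoms: none
Why: SN2 alkylation of the arylacetate enolate; a second alkylation is slowed by the congested tertiary enolate and the poor electrophile.

Step 9
Reactants: 16 methyl 2-(2-iodophenyl)-4,4-dimethoxybutanoate
Product: 17 2-(2-iodophenyl)-4,4-dimethoxybutanal (racemic)
Conditions: (i-Bu)2AlH (1.1 equiv), CH2Cl2, −78 °C; aq. potassium sodium tartrate
Reagents that add atoms: none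
Why: Partial ester reduction, in which the tetrahedral aluminium hemiacetal is stable at −78 °C and collapses to the aldehyde only on work-up.

Step 10
Reactants: 13 di-tert-butyl (5S,6R,9R)-6-hydroxy-4-oxo-1-azaspiro[4.5]dec-7-ene-1,9-dicarboxylate; 17 2-(2-iodophenyl)-4,4-dimethoxybutanal
Product: 18 di-tert-butyl 4-hydroxy-6-{[2-(2-iodophenyl)-4,4-dimethoxybutanoyl]oxy}-1-azaspiro[4.5]dec-7-ene-1,9-dicarboxylate (4-OH on the ring face of C10; both epimers at the aryl-bearing carbon)
Conditions: SmI2 (0.3 equiv), 17 (4 equiv), THF, −10 °C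
Reagents that add atoms: none
Why: Evans–Tishchenko reduction, in which the samarium-bound hemiacetal of the C6 hydroxyl with 17 passes its hydride to the C4 ketone on the face that carries C6; the new carbinol should therefore be anti to C6 (cis to C10) and the C6 oxygen leaves the step as the aryl-butanoate ester, which differentiates the two oxygens.

Step 11
Reactants: 18 di-tert-butyl 4-hydroxy-6-{[2-(2-iodophenyl)-4,4-dimethoxybutanoyl]oxy}-1-azaspiro[4.5]dec-7-ene-1,9-dicarboxylate
Product: 19 di-tert-butyl 4-[(tert-butyldimethylsilyl)oxy]-6-{[2-(2-iodophenyl)-4,4-dimethoxybutanoyl]oxy}-1-azaspiro[4.5]dec-7-ene-1,9-dicarboxylate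
Conditions: t-BuMe2SiOTf, 2,6-lutidine, CH2Cl2, −78 → −20 °C
Reagents that add atoms: tert-butyldimethylsilyl trifluoromethanesulfonate, CC(C)(C)[Si](C)(C)OS(=O)(=O)C(F)(F)F
Why: The silyl triflate silylates the hindered carbinol at low temperature, where the carbamate, the tert-butyl ester and the acetal should not be attacked.

Step 12
Reactants: 19 di-tert-butyl 4-[(tert-butyldimethylsilyl)oxy]-6-{[2-(2-iodophenyl)-4,4-dimethoxybutanoyl]oxy}-1-azaspiro[4.5]dec-7-ene-1,9-dicarboxylate
Product: 22 bridged eight-membered lactone amino acid (key-step precursor; both epimers at the aryl-bearing carbon), via amino acid aldehyde 20 (not isolated), via cyclic hemiaminal 21 (not isolated)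
Conditions: CF3CO2H/CH2Cl2 (1:2), H2O (5 equiv), 0 °C → rt; evaporate; then NaBH(OAc)3, NaOAc, ClCH2CH2Cl (0.005 M), rt
Reagents that add atoms: none
Why: Acidolysis removes the carbamate and the tert-butyl ester and hydrolyses the acetal, and the ammonium aldehyde then closes to the eight-membered hemiaminal/iminium that NaBH(OAc)3 reduces (intramolecular reductive amination); the acidic medium keeps nitrogen largely protonated, which should hold back acyl transfer from the neighbouring C6 ester to nitrogen.

Step 13
Reactants: 22 bridged eight-membered lactone amino acid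
Product: 26 tetracyclic azocine dicarboxylic acid (key-step product), via dipotassium carboxylate enolate 23 (not isolated), via silyl ketene acetal trimethylsilyl ester 24 (not isolated), via rearranged bis(trimethylsilyl) ester 25 (not isolated)
Conditions: KN(SiMe3)2 (2.2 equiv), THF/toluene, −78 °C; then Me3SiCl, −78 → 80 °C; aq. KH2PO4
Reagents that add atoms: none
Why: Proposed new method: KN(SiMe3)2 first forms the C9 carboxylate, which protects H9 from deprotonation, and then the lactone enolate; O-silylation gives a silyl ketene acetal whose C=C bond lies in the eight-membered ring and is therefore cis, and on warming a [3,3] shift bonds the aryl-bearing carbon to the alkene carbon C8 while the allylic C6–O bond breaks and the double bond moves to C6=C7. The closest known reaction type is the Ireland–Claisen ring contraction of allylic lactones that carry an exocyclic vinyl group; here the alkene lies in a second ring, so the ring size is kept and the lactone becomes a carbocycle. The azocane closes by this sigmatropic ring switch through a bicyclic transition state in which the CH2CH2N tether spans positions 1 and 4 of the six-atom array, which only the boat form allows. Indoline C2 (the former C8) is set by suprafacial delivery on the ring face that carried the C6–O bond, that is by the C6 configuration, and C3 by the ring-fixed ketene acetal geometry together with the enforced boat, which should place the carboxyl over the new C6=C7 bridge and the aryl group on the open side next to the C2–H bond. The step needs enolisation at the lactone α-carbon only (both epimers converge there) and a [3,3] shift instead of ionisation or 1,4-elimination; the carboxylate at C9, enolate formation at −78 °C and the neutral silyl ketene acetal are meant to secure this.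

Step 14
Reactants: 26 tetracyclic azocine dicarboxylic acid
Product: 27 dimethyl ester of 26 (ring alkene and 2-iodophenyl and silyl ether retained)
Conditions: Me3SiCHN2, toluene/MeOH (4:1), 0 °C
Reagents that add atoms: (trimethylsilyl)diazomethane, C[Si](C)(C)C=[N+]=[N-]
Why: Both carboxylic acids are O-methylated through the diazonium ion pair without base, so C9 should not epimerise.

Step 15
Reactants: 27 dimethyl ester
Product: 28 dihydro dimethyl ester (ring A saturated)
Conditions: 2-nitrobenzenesulfonyl hydrazide, Et3N, CH2Cl2, rt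
Reagents that add atoms: none
Why: Diimide reduction transfers H2 to the cis-disubstituted ring alkene in a concerted way and should leave the aryl iodide, the esters and the silyl ether alone.

Step 16
Reactants: 28 dihydro dimethyl ester
Product: 29 aryl azide (2-azidophenyl in place of 2-iodophenyl)
Conditions: NaN3, CuI (copper iodide, 20 mol%), N,N′-dimethylethane-1,2-diamine, sodium ascorbate, DMSO/H2O (5:1), 60 °C
Reagents that add atoms: sodium azide, [Na+].[N-]=[N+]=[N-]
Why: Copper-catalysed Ullmann-type iodide–azide exchange, in which the iodide and chelation by the neighbouring ester carbonyl should offset the ortho quaternary carbon.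

Step 17
Reactants: 29 aryl azide
Product: 30 N-unsubstituted indoline (N1–C2 bond formed)
Conditions: Rh2(esp)2 (esp = α,α,α′,α′-tetramethyl-1,3-benzenedipropanoate, 5 mol%), CF3CO2H (1.1 equiv), 4 Å molecular sieves, toluene, 110 °C; aq. NaHCO3
Reagents that add atoms: none
Why: Rhodium-nitrenoid insertion of the aryl azide into the tertiary C2–H bond that lies gauche to the aryl ring closes the five-membered ring with retention, which suits a bridgehead carbon that cannot become planar; protonation of the tertiary amine shields its lone pair and deactivates the CH2 groups near nitrogen.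

Step 18
Reactants: 30 N-unsubstituted indoline
Product: 31 N-methoxycarbonyl indoline silyl ether
Conditions: ClCO2Me, pyridine, DMAP (cat.), CH2Cl2, 0 → 40 °C
Reagents that add atoms: methyl chloroformate, COC(=O)Cl
Why: Carbamate formation at the hindered indoline nitrogen; the tertiary amine is acylated only reversibly at this temperature.

Step 19
Reactants: 31 N-methoxycarbonyl indoline silyl ether
Product: 32 CNP0144467.2 (target)
Conditions: HF·pyridine, THF, 0 °C → rt
Reagents that add atoms: none
Why: Fluoride cleavage of the silyl ether under weakly acidic conditions that should not epimerise C9 or touch the carbamate and esters.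

## Compound list

1 | 1-tert-butyl 2-methyl 3-oxopyrrolidine-1,2-dicarboxylate | COC(=O)C1N(C(=O)OC(C)(C)C)CCC1=O | starting material
2 | lithium 1-(tert-butoxycarbonyl)-3-oxopyrrolidine-2-carboxylate | [Li+].[O-]C(=O)C1N(C(=O)OC(C)(C)C)CCC1=O | intermediate
3 | 1-(tert-butoxycarbonyl)-2-[(dimethylamino)methyl]-3-oxopyrrolidine-2-carboxylic acid | CN(C)CC1(C(O)=O)N(C(=O)OC(C)(C)C)CCC1=O | intermediate
4 | tert-butyl 2-[(dimethylamino)methyl]-3-oxopyrrolidine-1-carboxylate (racemic) | CN(C)CC1N(C(=O)OC(C)(C)C)CCC1=O | intermediate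
5 | {[1-(tert-butoxycarbonyl)-3-oxopyrrolidin-2-yl]methyl}trimethylammonium iodide (racemic) | C[N+](C)(C)CC1N(C(=O)OC(C)(C)C)CCC1=O.[I-] | intermediate
6 | malondialdehyde tetrabutylammonium salt | CCCC[N+](CCCC)(CCCC)CCCC.[O-]/C=C/C=O | starting material
7 | (E)-3-[(tert-butyldimethylsilyl)oxy]prop-2-enal | CC(C)(C)[Si](C)(C)O/C=C/C=O | intermediate
8 | tert-butyl (triphenyl-λ5-phosphanylidene)acetate | CC(C)(C)OC(=O)C=P(c1ccccc1)(c1ccccc1)c1ccccc1 | starting material
9 | tert-butyl (2E,4E)-5-[(tert-butyldimethylsilyl)oxy]penta-2,4-dienoate | CC(C)(C)OC(=O)/C=C/C=C/O[Si](C)(C)C(C)(C)C | intermediate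
10 | tert-butyl 2-methylidene-3-oxopyrrolidine-1-carboxylate | C=C1N(C(=O)OC(C)(C)C)CCC1=O | intermediate
11 | rac-di-tert-butyl (5S,6R,9R)-6-[(tert-butyldimethylsilyl)oxy]-4-oxo-1-azaspiro[4.5]dec-7-ene-1,9-dicarboxylate (both enantiomers) | CC(C)(C)OC(=O)[C@@H]1C[C@]2(N(C(=O)OC(C)(C)C)CCC2=O)[C@H](O[Si](C)(C)C(C)(C)C)C=C1.CC(C)(C)OC(=O)[C@H]1C[C@@]2(N(C(=O)OC(C)(C)C)CCC2=O)[C@@H](O[Si](C)(C)C(C)(C)C)C=C1 | intermediate
12 | di-tert-butyl (5S,6R,9R)-6-[(tert-butyldimethylsilyl)oxy]-4-oxo-1-azaspiro[4.5]dec-7-ene-1,9-dicarboxylate | CC(C)(C)OC(=O)[C@@H]1C[C@]2(N(C(=O)OC(C)(C)C)CCC2=O)[C@H](O[Si](C)(C)C(C)(C)C)C=C1 | intermediate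
13 | di-tert-butyl (5S,6R,9R)-6-hydroxy-4-oxo-1-azaspiro[4.5]dec-7-ene-1,9-dicarboxylate | CC(C)(C)OC(=O)[C@@H]1C[C@]2(N(C(=O)OC(C)(C)C)CCC2=O)[C@H](O)C=C1 | intermediate
14 | methyl 2-(2-iodophenyl)acetate | COC(=O)Cc1ccccc1I | starting material
15 | 2-bromo-1,1-dimethoxyethane | COC(CBr)OC | starting material
16 | methyl 2-(2-iodophenyl)-4,4-dimethoxybutanoate (racemic) | COC(=O)C(CC(OC)OC)c1ccccc1I | intermediate
17 | 2-(2-iodophenyl)-4,4-dimethoxybutanal (racemic) | O=CC(CC(OC)OC)c1ccccc1I | intermediate
18 | di-tert-butyl 4-hydroxy-6-{[2-(2-iodophenyl)-4,4-dimethoxybutanoyl]oxy}-1-azaspiro[4.5]dec-7-ene-1,9-dicarboxylate (core as in 12; 4-OH cis to C10; epimers at the aryl-bearing carbon) | CC(C)(C)OC(=O)[C@@H]1C[C@]2(N(C(=O)OC(C)(C)C)CC[C@H]2O)[C@H](OC(=O)C(CC(OC)OC)c3ccccc3I)C=C1 | intermediate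
19 | 4-O-tert-butyldimethylsilyl ether of 18 | CC(C)(C)OC(=O)[C@@H]1C[C@]2(N(C(=O)OC(C)(C)C)CC[C@H]2O[Si](C)(C)C(C)(C)C)[C@H](OC(=O)C(CC(OC)OC)c3ccccc3I)C=C1 | intermediate
20 | amino acid aldehyde: 6-{[2-(2-iodophenyl)-4-oxobutanoyl]oxy}-4-silyloxy-1-azaspiro[4.5]dec-7-ene-9-carboxylic acid with free NH | OC(=O)[C@@H]1C[C@]2(NCC[C@H]2O[Si](C)(C)C(C)(C)C)[C@H](OC(=O)C(CC=O)c3ccccc3I)C=C1 | intermediate
21 | cyclic hemiaminal: eight-membered lactone with N–CH(OH) | OC(=O)[C@@H]1C[C@@]23[C@H](OC(=O)C(c4ccccc4I)CC(O)N2CC[C@H]3O[Si](C)(C)C(C)(C)C)C=C1 | intermediate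
22 | bridged eight-membered lactone amino acid (key-step precursor): N1–CH2CH2–CH(2-iodophenyl)–CO–O–C6 bridge on the spiro-cyclohexene, free 9-CO2H, 4-OSi(t-Bu)Me2 | OC(=O)[C@@H]1C[C@@]23[C@H](OC(=O)C(c4ccccc4I)CCN2CC[C@H]3O[Si](C)(C)C(C)(C)C)C=C1 | intermediate
23 | dipotassium carboxylate enolate of 22 | [K+].[K+].[O-]C(=O)[C@@H]1C[C@@]23[C@H](O/C([O-])=C(c4ccccc4I)\CCN2CC[C@H]3O[Si](C)(C)C(C)(C)C)C=C1 | intermediate
24 | silyl ketene acetal trimethylsilyl ester of 22 (ring-cis C=C) | C[Si](C)(C)OC(=O)[C@@H]1C[C@@]23[C@H](O/C(O[Si](C)(C)C)=C(c4ccccc4I)\CCN2CC[C@H]3O[Si](C)(C)C(C)(C)C)C=C1 | intermediate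
25 | rearranged bis(trimethylsilyl) ester | C[Si](C)(C)OC(=O)[C@@H]1C[C@@]23C=C[C@@H]1[C@](c1ccccc1I)(C(=O)O[Si](C)(C)C)CCN2CC[C@H]3O[Si](C)(C)C(C)(C)C | intermediate
26 | tetracyclic azocine dicarboxylic acid (key-step product): azocane N–CH2CH2–C(2-iodophenyl)(CO2H) joined to the former C8; C6=C7 alkene; 9-CO2H; silyl ether | OC(=O)[C@@H]1C[C@@]23C=C[C@@H]1[C@](c1ccccc1I)(C(=O)O)CCN2CC[C@H]3O[Si](C)(C)C(C)(C)C | intermediate
27 | dimethyl ester of 26 | COC(=O)[C@@H]1C[C@@]23C=C[C@@H]1[C@](c1ccccc1I)(C(=O)OC)CCN2CC[C@H]3O[Si](C)(C)C(C)(C)C | intermediate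
28 | dihydro dimethyl ester (ring A saturated) | COC(=O)[C@@H]1C[C@@]23CC[C@@H]1[C@](c1ccccc1I)(C(=O)OC)CCN2CC[C@H]3O[Si](C)(C)C(C)(C)C | intermediate
29 | aryl azide | COC(=O)[C@@H]1C[C@@]23CC[C@@H]1[C@](c1ccccc1N=[N+]=[N-])(C(=O)OC)CCN2CC[C@H]3O[Si](C)(C)C(C)(C)C | intermediate
30 | N-unsubstituted indoline silyl ether | COC(=O)[C@@H]1C[C@@]23CC[C@@]14Nc1ccccc1[C@@]4(C(=O)OC)CCN2CC[C@H]3O[Si](C)(C)C(C)(C)C | intermediate
31 | N-methoxycarbonyl indoline silyl ether | COC(=O)[C@@H]1C[C@@]23CC[C@@]14N(C(=O)OC)c1ccccc1[C@@]4(C(=O)OC)CCN2CC[C@H]3O[Si](C)(C)C(C)(C)C | intermediate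
32 | CNP0144467.2 | COC(=O)[C@@H]1C[C@@]23CC[C@@]14N(C(=O)OC)c1ccccc1[C@@]4(C(=O)OC)CCN2CC[C@H]3O | target

## Step count and risks

Total step count: 19 (including the resolution).
Longest linear sequence: 15 steps (1, 2, 5, 6, 7, 10, 11, 12, 13, 14, 15, 16, 17, 18, 19).

Three steps most likely to fail:

1. Step 13 (ring-switching Ireland–Claisen rearrangement). The tether may not let the ketene acetal reach the boat array under the ring face, so that the silyl ketene acetal survives or ionises at the allylic C–O bond, or enolisation at the congested lactone α-carbon may stay incomplete. The fallback uses known chemistry, sets out from 19 and returns at 27. The open-chain ester 19 is rearranged before any medium ring exists, with KN(SiMe3)2 (1.1 equiv) and Me3SiCl in THF from −78 °C to rt; this is an Ireland–Claisen rearrangement of an acyclic allylic α-aryl ester, in which the bulky C9 tert-butyl ester is not expected to be enolised by one equivalent of base. It should give the open-chain Claisen acid F1 with the same suprafacial transfer to C8 but without ring control at the new quaternary carbon. Me3SiCHN2 then gives its methyl ester F2. CF3CO2H/H2O followed by NaBH(OAc)3 closes the azocane at nitrogen by intramolecular reductive amination to the azocane amino acid F3, at which stage the unwanted epimer at the quaternary carbon is separated. Me3SiCHN2 converts F3 into 27.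

2. Step 12 (deprotection and eight-membered ring closure at nitrogen). Once nitrogen is free, the neighbouring C6 ester may pass its acyl group to nitrogen, or the eight-membered iminium may form more slowly than the aldehyde is reduced or oligomerises. The fallback sets out from 13 and returns at 22; nitrogen is alkylated before the C6 aryl-butanoate exists and the lactone is closed last.
   - Evans–Tishchenko reduction of 13 with acetaldehyde and SmI2 gives the C6 acetate F4.
   - t-BuMe2SiOTf/2,6-lutidine gives the silyl ether F5.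
   - K2CO3 in MeOH frees the C6 alcohol F6.
   - H2SO4 in tert-butyl acetate removes only the carbamate to give the secondary amine F7.
   - Aqueous CF3CO2H converts 16 into methyl 2-(2-iodophenyl)-4-oxobutanoate F8.
   - NaBH(OAc)3 joins F7 and F8 to the N-alkylated hydroxy methyl ester F9.
   - LiOH cleaves the methyl ester to the seco acid F10.
   - 2-Methyl-6-nitrobenzoic anhydride and DMAP at high dilution close the lactone tert-butyl ester F11.
   - CF3CO2H cleaves the tert-butyl ester and gives 22.

3. Step 5 (Diels–Alder reaction with the enone made in the flask). The push–pull diene may react too slowly, so that the enone dimerises by hetero-Diels–Alder reaction, and the ester may lower the orbital coefficient at its terminus and erode the regiocontrol. The fallback sets out from 9 (with 5) and returns at 11; the ester is taken off the diene before the cycloaddition and restored afterwards.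
   - (i-Bu)2AlH reduces 9 to the dienol F12.
   - t-BuMe2SiCl/imidazole gives the bis-silyl diene F13, a plain 1-silyloxy diene.
   - Cycloaddition with 10 released from 5 under the conditions of step 5 gives the cycloadduct F14.
   - HF·pyridine buffered with pyridine frees the primary alcohol F15.
   - Dess–Martin periodinane gives the aldehyde F16.
   - NaClO2/NaH2PO4/2-methylbut-2-ene gives the acid F17.
   - tert-Butyl 2,2,2-trichloroacetimidate returns 11.

Further compounds

F1 | step 13 | open-chain Claisen acid: 2-[1-Boc-9-(tert-butoxycarbonyl)-4-silyloxy-1-azaspiro[4.5]dec-6-en-8-yl]-2-(2-iodophenyl)-4,4-dimethoxybutanoic acid (epimers at the quaternary carbon) | CC(C)(C)OC(=O)[C@@H]1C[C@]2(N(C(=O)OC(C)(C)C)CC[C@H]2O[Si](C)(C)C(C)(C)C)C=C[C@@H]1C(CC(OC)OC)(C(=O)O)c3ccccc3I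
F2 | step 13 | methyl ester of F1 | CC(C)(C)OC(=O)[C@@H]1C[C@]2(N(C(=O)OC(C)(C)C)CC[C@H]2O[Si](C)(C)C(C)(C)C)C=C[C@@H]1C(CC(OC)OC)(C(=O)OC)c3ccccc3I
F3 | step 13 | azocane amino acid (free 9-CO2H, methyl ester at the quaternary carbon) | OC(=O)[C@@H]1C[C@@]23C=C[C@@H]1[C@](c1ccccc1I)(C(=O)OC)CCN2CC[C@H]3O[Si](C)(C)C(C)(C)C
F4 | step 12 | C6 acetate with free C4 carbinol | CC(C)(C)OC(=O)[C@@H]1C[C@]2(N(C(=O)OC(C)(C)C)CC[C@H]2O)[C@H](OC(C)=O)C=C1
F5 | step 12 | C4 silyl ether of F4 | CC(C)(C)OC(=O)[C@@H]1C[C@]2(N(C(=O)OC(C)(C)C)CC[C@H]2O[Si](C)(C)C(C)(C)C)[C@H](OC(C)=O)C=C1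
F6 | step 12 | C6 alcohol with C4 silyl ether | CC(C)(C)OC(=O)[C@@H]1C[C@]2(N(C(=O)OC(C)(C)C)CC[C@H]2O[Si](C)(C)C(C)(C)C)[C@H](O)C=C1
F7 | step 12 | secondary amine (carbamate removed, tert-butyl ester kept) | CC(C)(C)OC(=O)[C@@H]1C[C@]2(NCC[C@H]2O[Si](C)(C)C(C)(C)C)[C@H](O)C=C1
F8 | step 12 | methyl 2-(2-iodophenyl)-4-oxobutanoate | COC(=O)C(CC=O)c1ccccc1I
F9 | step 12 | N-alkylated hydroxy methyl ester | CC(C)(C)OC(=O)[C@@H]1C[C@]2(N(CCC(C(=O)OC)c3ccccc3I)CC[C@H]2O[Si](C)(C)C(C)(C)C)[C@H](O)C=C1
F10 | step 12 | seco acid | CC(C)(C)OC(=O)[C@@H]1C[C@]2(N(CCC(C(=O)O)c3ccccc3I)CC[C@H]2O[Si](C)(C)C(C)(C)C)[C@H](O)C=C1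
F11 | step 12 | lactone tert-butyl ester (tert-butyl ester of 22) | CC(C)(C)OC(=O)[C@@H]1C[C@@]23[C@H](OC(=O)C(c4ccccc4I)CCN2CC[C@H]3O[Si](C)(C)C(C)(C)C)C=C1
F12 | step 5 | (2E,4E)-5-[(tert-butyldimethylsilyl)oxy]penta-2,4-dien-1-ol | OC/C=C/C=C/O[Si](C)(C)C(C)(C)C
F13 | step 5 | bis-silyl diene: (1E,3E)-1,5-bis[(tert-butyldimethylsilyl)oxy]penta-1,3-diene | CC(C)(C)[Si](C)(C)OC/C=C/C=C/O[Si](C)(C)C(C)(C)C
F14 | step 5 | cycloadduct with 9-CH2OSi(t-Bu)Me2 (racemic; relative configuration shown) | CC(C)(C)[Si](C)(C)OC[C@@H]1C[C@]2(N(C(=O)OC(C)(C)C)CCC2=O)[C@H](O[Si](C)(C)C(C)(C)C)C=C1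
F15 | step 5 | primary alcohol (racemic; relative configuration shown) | OC[C@@H]1C[C@]2(N(C(=O)OC(C)(C)C)CCC2=O)[C@H](O[Si](C)(C)C(C)(C)C)C=C1
F16 | step 5 | aldehyde (racemic; relative configuration shown) | O=C[C@@H]1C[C@]2(N(C(=O)OC(C)(C)C)CCC2=O)[C@H](O[Si](C)(C)C(C)(C)C)C=C1
F17 | step 5 | 9-carboxylic acid (racemic; relative configuration shown) | OC(=O)[C@@H]1C[C@]2(N(C(=O)OC(C)(C)C)CCC2=O)[C@H](O[Si](C)(C)C(C)(C)C)C=C1
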